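Atom numbering used throughout: ring A is C1–C5 plus C10, ring B is C5–C10, the isopropenyl group on C7 is C11 (sp2 carbon), C12 (methylene) and C13 (methyl). Ring A intermediates are named with these locants.

## Analysis of the target

The target 30 is a cis-fused eremophilane-type decalin. Ring A carries the C2 ketone, a secondary methyl at C4 and the quaternary methyl at C5; ring B carries the isopropenyl group at C7, an acetate at C8 and a tiglate at C9. The six stereocentres are 4S,5R,7R,8R,9S,10S. Both methyls, H-10 and the isopropenyl group lie on one face. The two acyloxy groups lie on the other face, cis to each other and to the ring A bonds at C5 and C10, which is the concave face of the cis-decalin. In the chair–chair conformer that avoids a syn-axial methyl/isopropenyl contact, the isopropenyl and C8 acetoxy groups are equatorial and the C9 tigloyloxy group is axial, between the ring fusion and C8. Sensitive groups are the isopropenyl olefin (acid), the tiglate (E geometry, conjugate addition), the cis-vicinal diester (acyl migration) and the ketone. The hard part is the oxygen pair on the concave face next to the vicinal quaternary/tertiary methyl pair. Any oxidant attacking a C8=C9 olefin, and any carbon nucleophile adding to a C9 aldehyde, would approach anti to the quaternary C5 and put the C9 oxygen on the wrong side. The route therefore has to make the C9–H bond last, from a ketone. The strategy rests on C6: a methylene between quaternary C5 and the isopropenyl-bearing C7. That is what a primary C6 radical produces when it adds to C7 of a 2-methylallyl sulfone and the sulfonyl radical leaves, so closing ring B at C6–C7 also creates the isopropenyl group with no later redox step.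

## Retrosynthetic reasoning

**30 to 27.** The two ester C–O bonds are cut first. The tiglate comes from tigloyl chloride 29 acting on the monoacetate 28, and 28 comes from the keto diol 27 by acetylation of the more accessible equatorial C8 hydroxyl. Diol 27 comes from the doubly ketal-protected decalin 26 by one hydrolysis. Removing the acetonide while keeping the C2 dioxolane is not reliable, so both are taken off together.

**26 to 23.** The C6–C7 bond is cut. It is the only ring B bond whose formation from a primary radical and a 2-methylallyl sulfone gives the isopropenyl group in the same event and leaves the quaternary centre untouched. Forward, the N-acyloxyphthalimide 23 has to fragment reductively to the C6 radical, close 6-exo onto C7 and lose the sulfonyl radical. Ester 23 comes from acid 21 and N-hydroxyphthalimide 22.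

**21 to 18.** The acetic acid arm on C5 is carried as a vinyl group and unmasked late by anti-Markovnikov hydration and oxidation (18 to 20 to 21). An ester in this position would need acid or hydroxide for its removal, which the two ketals or the allylic sulfone would not all tolerate, and it would interfere with the organometallic and hydride steps. The vinyl group is inert to all of them and is distinguished at the end from the trisubstituted, sulfone-bearing olefin by its substitution.

**18 to 16.** The acetonide 18 comes from diol 17. In 17 the C12–S bond is cut back to the vinyl epoxide 16. A palladium allylic substitution with a sulfinate at C12 makes the allylic sulfone, the C7=C11 olefin and the free C8 hydroxyl in one step, and the C8–O bond is never broken. This avoids an olefination reagent that carries a β-sulfonyl group, which would simply eliminate sulfinate.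

**16 to 15.** The epoxide oxygen at C8 is introduced by a reagent-controlled epoxidation of the secondary allylic alcohol 15. With C9 already correct, this is the matched case and gives the erythro relationship that becomes the cis diol.

**15 to 9 and 10.** The C9 carbinol is made by hydride addition to the dienone 14, not by adding carbon to an aldehyde. With C5 as the large group on C10, Felkin–Anh addition of hydride to the C9 ketone leaves the oxygen on the required side, whereas addition of the C8 carbon to aldehyde 9 gives mainly the other epimer. The C8–C9 bond is therefore made without regard to configuration (9 with the enyne 10 to 13), and 13 is oxidised to 14 and reduced.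

**9 to 6.** Aldehyde 9 comes from alcohol 8 by oxidation. Alcohol 8 comes from the silyl enol ether 7 by ketalisation with loss of the primary silyl group. The vinyl group of 7 comes from the C5 formyl group of 6 by methylenation.

**6 to 4 and 5.** Ring A is cut at C3–C4 and C5–C10 into the 2-silyloxydiene 4 and tiglaldehyde 5. This Diels–Alder reaction sets all three ring A stereocentres at once: the E geometry of 5 gives the cis methyls, the formyl-endo transition state gives C10, and a chiral Lewis acid gives the absolute configuration. The silyloxy group and the C10 substituent both direct the same regiochemistry. A chiral-pool entry by conjugate addition and alkylation of a terpene-derived cyclohexenone would set C4 and C5 equally well, but it leaves the carbonyl on C10 and needs a carbonyl transposition before C10 can be set, at a cost of several steps.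

**4 to 1 and 2.** Diene 4 comes from enone 3 by O-silylation, and 3 from the aldehyde 1 and the stabilised ylide 2 by Wittig olefination.

## Alternatives that were turned down

**Alternative 1:** Ring B is cut at C5–C6 and C9–C10. Forward, 2-methoxy-5-methyl-1,4-benzoquinone A1 and (E)-1-(tert-butyldimethylsilyloxy)buta-1,3-diene A2 combine in an endo Diels–Alder reaction under a chiral Lewis acid to give the cis-fused methoxy enedione A3.
- For: one catalytic step makes the ring fusion and sets C5, C10 and C9 together, with the C9 oxygen correctly placed relative to H-10. On bonds and stereocentres formed in the key step it is stronger than the radical closure, which sets only C7.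
- Against: A3 has ring A at the wrong oxidation pattern. C1 and C4 are carbonyls and C2 is an enol ether. C4 must become a methyl-bearing stereocentre cis to the C5 methyl at a neopentyl position, C1 must be deoxygenated, and the C7=C8 olefin must be turned into a trans isopropenyl/oxygen pair with the oxygen on the concave face.
- Comparison: each correction costs steps and raises a new selectivity question. The chosen route has ring A with its final substituents after one cycloaddition and makes the isopropenyl group in the ring closure.

**Alternative 2:** Ring B is closed at C5–C6 by an anionic oxy-Cope rearrangement of a bridged vinyl carbinol alkoxide, with cleavage of C3–C8, giving the cis-decalin ketone A4.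
- For: the rearrangement is concerted and stereospecific, so the cis fusion and the quaternary C5 follow from the geometry of the bicycle. A4 has a ketone at C8 and a ketal at C9. Hydride reduction of ring carbonyls from the open convex face would give exactly the hindered concave hydroxyls, and on this point it is stronger than the acyclic construction of C8 and C9 used here.
- Against: the bridged precursor comes from dearomatisation and cycloaddition of an ortho-methoxyphenol, which is racemic unless an asymmetric variant is found. The isopropenyl group must be attached at C7 next to the C8 ketone, where elimination tends to give the conjugated isopropylidene. C4 must be set by reducing the C3=C4 olefin beside the quaternary centre.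
- Comparison: the chosen route settles absolute configuration and C4 in the first ring-forming step and needs no adjustment at C7 after closure.

**Alternative 3:** Ring B is cut at C7–C8. Forward, an alkylaluminium chloride activates a C8 aldehyde, which undergoes a type 1 carbonyl-ene reaction with a prenyl group on C5 to give the homoallylic alcohol A5.
- For: this is the closest competitor. The reaction type is well precedented, which the radical closure is not. It sets C7 and C8 together and forms the isopropenyl group by hydrogen transfer. A5 has a free C8 hydroxyl and a protected C9 oxygen, so the two esters go on without a selectivity problem, which is better than the end game here.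
- Against: it needs an α-alkoxy aldehyde at C8 with C9 already in place, so the contra-steric C9 problem remains. That aldehyde is epimerisable and chelating under the Lewis acid, which also threatens the dioxolane and the benzylic ether. Two stereocentres depend on a single chair.
- Comparison: the chosen strategy fixes C8 and C9 beforehand in a rigid acetonide and leaves only C7 to the closure, under neutral conditions. It pays with a less precedented key step and an acylation-selectivity problem at the end.

Key step: step 16

Assumption: the (R)-diphenylprolinol-derived oxazaborolidinium catalyst of step 3 is taken to expose the enal face that leads to 6; if the sense is the reverse, the (S)-catalyst is meant.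

## Route

Step 1
Reactants: 1 (tert-butyldimethylsilyloxy)acetaldehyde; 2 1-(triphenylphosphoranylidene)propan-2-one
Product: 3 (E)-5-(tert-butyldimethylsilyloxy)pent-3-en-2-one
Conditions: CH2Cl2, rt to 40 °C
Reagents that add atoms: none
Why: Wittig olefination with a ketone-stabilised ylide, which should give the E-enone; the aldehyde has no other electrophilic site.

Step 2
Reactants: 3 (E)-5-(tert-butyldimethylsilyloxy)pent-3-en-2-one
Product: 4 (E)-5-(tert-butyldimethylsilyloxy)-2-(triisopropylsilyloxy)penta-1,3-diene
Conditions: TIPSOTf, Et3N, CH2Cl2, 0 °C
Reagents that add atoms: triisopropylsilyl trifluoromethanesulfonate, CC(C)[Si](C(C)C)(C(C)C)OS(=O)(=O)C(F)(F)F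
Why: Soft enolisation and O-silylation at the methyl group of the enone gives the cross-conjugated 2-silyloxydiene; the E olefin (later C1=C10) is not touched.

Step 3
Reactants: 4 (E)-5-(tert-butyldimethylsilyloxy)-2-(triisopropylsilyloxy)penta-1,3-diene; 5 tiglaldehyde, (E)-2-methylbut-2-enal
Product: 6 5-formyl-4,5-dimethyl-10-[(tert-butyldimethylsilyloxy)methyl]-2-(triisopropylsilyloxy)cyclohex-1-ene (4-methyl and 5-methyl cis; formyl and C10 arm cis to each other and trans to the methyls; C4, C5, C10 as in the target)
Conditions: (R)-3,3-diphenyl-1-(o-tolyl)tetrahydro-1H,3H-pyrrolo[1,2-c][1,3,2]oxazaborole·Tf2NH (20 mol %), CH2Cl2, −78 to −40 °C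
Reagents that add atoms: none
Why: Enantioselective Diels–Alder reaction of an α-substituted enal activated by a chiral oxazaborolidinium Lewis acid; the C2 silyloxy group and the C10 substituent both direct C3 to the β-carbon C4 and C10 to the formyl-bearing C5. The E geometry of 5 places the two methyls cis, the formyl-endo transition state places the C10 arm cis to the formyl group, and the catalyst sets the absolute configuration.

Step 4
Reactants: 6 5-formyl-4,5-dimethyl-10-[(tert-butyldimethylsilyloxy)methyl]-2-(triisopropylsilyloxy)cyclohex-1-ene
Product: 7 4,5-dimethyl-5-vinyl-10-[(tert-butyldimethylsilyloxy)methyl]-2-(triisopropylsilyloxy)cyclohex-1-ene (configuration as in 6)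
Conditions: Ph3PCH3Br, KOtBu, THF, 0 °C to rt
Reagents that add atoms: methyltriphenylphosphonium bromide, C[P+](c1ccccc1)(c1ccccc1)c1ccccc1.[Br-]
Why: Wittig methylenation of a non-enolisable neopentyl aldehyde; the vinyl group is the masked acetic acid arm (its inner carbon is C6) and survives every step up to step 13.

Step 5
Reactants: 7 4,5-dimethyl-5-vinyl-10-[(tert-butyldimethylsilyloxy)methyl]-2-(triisopropylsilyloxy)cyclohex-1-ene
Product: 8 [4,5-dimethyl-5-vinyl-2,2-(ethylenedioxy)cyclohex-10-yl]methanol (configuration as in 6)
Conditions: ethylene glycol (10 equiv), p-TsOH·H2O (10 mol %), benzene, 60 °C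
Reagents that add atoms: ethylene glycol, OCCO
Why: Acid-catalysed ketalisation: protonation of the silyl enol ether at C1 gives the C2 oxocarbenium ion, which is trapped as the spiro-dioxolane, and the primary silyl ether is cleaved under the same conditions. A bridged mixed ketal through the C9 oxygen is more strained and should revert to the dioxolane under equilibrium; no stereocentre is epimerisable.

Step 6
Reactants: 8 [4,5-dimethyl-5-vinyl-2,2-(ethylenedioxy)cyclohex-10-yl]methanol
Product: 9 4,5-dimethyl-5-vinyl-2,2-(ethylenedioxy)cyclohexane-10-carbaldehyde (configuration as in 6)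
Conditions: Dess–Martin periodinane, pyridine, CH2Cl2, 0 °C
Reagents that add atoms: none
Why: Dess–Martin oxidation under buffered, non-basic conditions, so the α-stereocentre C10 of the aldehyde is not exposed to epimerisation.

Step 7
Reactants: 9 4,5-dimethyl-5-vinyl-2,2-(ethylenedioxy)cyclohexane-10-carbaldehyde; 10 2-methylbut-1-en-3-yne
Product: 13 (E)-1-[4,5-dimethyl-5-vinyl-2,2-(ethylenedioxy)cyclohex-10-yl]-4-methylpenta-2,4-dien-1-ol as a mixture of C9 epimers, via (E)-3-methylbuta-1,3-dienylzirconocene chloride 11 (not isolated), via methyl[(E)-3-methylbuta-1,3-dienyl]zinc 12 (not isolated)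
Conditions: Cp2Zr(H)Cl, CH2Cl2, rt; Me2Zn, toluene, −65 °C; then 9, 0 °C
Reagents that add atoms: none
Why: Hydrozirconation of the terminal alkyne (syn addition, zirconium at the terminus) and zirconium-to-zinc transmetalation give an E-dienylzinc that adds to the aldehyde and leaves the ketal and the vinyl group alone. The epimer ratio at C9 does not matter because the carbinol is oxidised in the next step.

Step 8
Reactants: 13 (E)-1-[4,5-dimethyl-5-vinyl-2,2-(ethylenedioxy)cyclohex-10-yl]-4-methylpenta-2,4-dien-1-ol
Product: 14 (E)-1-[4,5-dimethyl-5-vinyl-2,2-(ethylenedioxy)cyclohex-10-yl]-4-methylpenta-2,4-dien-1-one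
Conditions: Dess–Martin periodinane, pyridine, CH2Cl2, 0 °C
Reagents that add atoms: none
Why: Dess–Martin oxidation of the dienylic alcohol converges both C9 epimers on one ketone under conditions too mild to epimerise C10.

Step 9
Reactants: 14 (E)-1-[4,5-dimethyl-5-vinyl-2,2-(ethylenedioxy)cyclohex-10-yl]-4-methylpenta-2,4-dien-1-one
Product: 15 the C9 alcohol of 14 with the C9 oxygen placed as in the target, (E)-dienol
Conditions: NaBH4, CeCl3·7H2O, MeOH/CH2Cl2, −78 °C
Reagents that add atoms: none
Why: Luche 1,2-reduction under Felkin–Anh control: the quaternary C5 stands anti to the incoming hydride, C1 sits on the oxygen side and H-10 towards C8, so hydride enters on the face that leaves the C9 oxygen as the target needs. The same sense is known for hydride reduction of 20-oxo steroids, whose α-carbon has the same quaternary/methylene/hydrogen environment.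

Step 10
Reactants: 15 (E)-dienol with C9 configured as in the target
Product: 16 erythro epoxy alcohol: the (7S,8S)-7,8-epoxide of 15, with isopropenyl on C7 and the free C9 hydroxyl
Conditions: Ti(OiPr)4 (0.3 equiv), L-(+)-diisopropyl tartrate (0.36 equiv), t-BuOOH, 4 Å MS, CH2Cl2, −20 °C
Reagents that add atoms: tert-butyl hydroperoxide, CC(C)(C)OO
Why: Sharpless asymmetric epoxidation of a secondary allylic alcohol in its matched sense: with the L-(+)-tartrate, 15 has the fast-reacting carbinol configuration and should give the erythro epoxy alcohol, which fixes C8 as in the target. Only the olefin next to the carbinol is activated; the isopropenyl terminus and the C5 vinyl group are not.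

Step 11
Reactants: 16 erythro (7S,8S)-epoxy alcohol
Product: 17 C8,C9-diol carrying the (E)-2-methyl-3-(phenylsulfonyl)prop-1-enyl group on C8 (C7=C11 olefin, sulfone on C12)
Conditions: Pd(PPh3)4 (5 mol %), PhSO2Na, AcOH (1 equiv), THF/MeOH, 0 °C to rt
Reagents that add atoms: sodium benzenesulfinate, [Na+].[O-]S(=O)c1ccccc1
Why: Tsuji–Trost opening of a vinyl epoxide: zerovalent palladium ionises the allylic C7–O bond and the sulfinate attacks the unhindered terminus C12 (1,4-addition), releasing the C8 hydroxyl with its configuration untouched. The C7=C11 olefin should form mainly as the E isomer, and its geometry is lost again in step 16.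

Step 12
Reactants: 17 C8,C9-diol allylic sulfone
Product: 18 C8/C9 acetonide of 17 (cis-dioxolane)
Conditions: 2,2-dimethoxypropane, PPTS (cat.), CH2Cl2, rt
Reagents that add atoms: 2,2-dimethoxypropane, COC(C)(C)OC
Why: Acid-catalysed transketalisation of the erythro diol gives the cis-fused dioxolane, which protects both hydroxyls and holds the C7 and C10 arms on the same side.

Step 13
Reactants: 18 C8/C9 acetonide with the C5 vinyl group
Product: 20 primary alcohol (2-hydroxyethyl arm on C5), via B-alkyl-9-borabicyclo[3.3.1]nonane 19 (not isolated)
Conditions: 9-BBN, THF, 0 °C to rt; then 30% H2O2, aq. NaOH, 0 °C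
Reagents that add atoms: hydrogen peroxide, OO
Why: Hydroboration–oxidation: 9-BBN reacts with the monosubstituted vinyl group far faster than with the trisubstituted, sulfone-deactivated C7=C11 olefin and puts boron on the terminal carbon.

Step 14
Reactants: 20 primary alcohol
Product: 21 carboxylic acid (C5–CH2–CO2H; the methylene is C6)
Conditions: TEMPO (0.2 equiv), PhI(OAc)2 (2.5 equiv), MeCN/H2O, rt
Reagents that add atoms: water, O
Why: Oxoammonium-mediated oxidation of the primary alcohol through the aldehyde hydrate to the acid; sulfone, ketals and the electron-poor olefin are inert to it.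

Step 15
Reactants: 21 carboxylic acid; 22 N-hydroxyphthalimide
Product: 23 N-acyloxyphthalimide of 21 (C8/C9 acetonide, C2 dioxolane, (E)-allylic phenyl sulfone)
Conditions: N,N′-diisopropylcarbodiimide, DMAP (cat.), CH2Cl2, rt
Reagents that add atoms: none
Why: Steglich-type carbodiimide esterification gives the redox-active ester under neutral conditions that leave both ketals and the allylic sulfone unchanged.

Step 16
Reactants: 23 N-acyloxyphthalimide
Product: 26 cis-decalin with C7 isopropenyl group; C8/C9 acetonide; C2 dioxolane, via primary C6 radical 24 (not isolated), via tertiary C11 radical 25 (not isolated)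
Conditions: undivided cell, reticulated vitreous carbon cathode, Zn anode, n-Bu4NBF4 (0.1 M), DMF, 0.005 M, constant current, rt
Reagents that add atoms: none
Why: Proposed new method: cathodic one-electron reduction of the N-acyloxyphthalimide gives a radical anion that fragments to phthalimide anion, carbon dioxide and the primary C6 radical 24; 24 adds to C7 of the allylic sulfone to give the tertiary radical 25, which expels the phenylsulfonyl radical (reduced to sulfinate at the cathode while zinc is oxidised at the anode) and leaves the isopropenyl group. The closest known reaction types are the decarboxylative radical allylation of redox-active esters with allyl sulfones and the electroreductive generation of alkyl radicals from N-acyloxyphthalimides for conjugate addition; their ring-forming combination has not been shown. Ring B closes in the 6-exo-trig mode through a chair-like transition state that corresponds to the decalin chair with H-10 axial and C1 equatorial to the new ring. The one new stereocentre, C7, is set by this chair: the C7=C11 unit is pseudo-equatorial and trans to the equatorial C8–O bond, which gives 7R, whereas the other chair, leading to the C7 epimer, would put C1 axial and syn to an axial C8–O bond. The cis-acetonide keeps C6 and C7 within reach by holding both arms on one side of the dioxolane. The step needs reduction of the redox-active ester at a potential well short of that of the aryl sulfone, and it needs cyclisation to outrun hydrogen transfer and further reduction of 24, which high dilution and low current density favour.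

Step 17
Reactants: 26 cis-decalin acetonide dioxolane
Product: 27 8,9-dihydroxy-7-isopropenyl-4,5-dimethyl-cis-decalin-2-one (keto diol, configuration as in the target)
Conditions: 1 M aq. HCl/THF (1:3), rt
Reagents that add atoms: water, O
Why: Acid hydrolysis removes the acetonide and the dioxolane in one operation; the acid is kept dilute and cold enough that the isopropenyl group is not hydrated or isomerised.

Step 18
Reactants: 27 keto diol
Product: 28 8-O-acetyl keto diol (C9 hydroxyl free)
Conditions: Ac2O (1.1 equiv), pyridine, CH2Cl2, −20 to 0 °C
Reagents that add atoms: acetic anhydride, CC(=O)OC(C)=O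
Why: Selective acylation: the C8 hydroxyl is equatorial and open, the C9 hydroxyl is axial and flanked by the ring fusion, so one equivalent of anhydride at low temperature should react at C8.

Step 19
Reactants: 28 8-O-acetyl keto diol; 29 tigloyl chloride, (E)-2-methylbut-2-enoyl chloride
Product: 30 target, (4S,5R,7R,8R,9S,10S)-8-acetoxy-9-tigloyloxy-eremophil-11-en-2-one
Conditions: 29 (3 equiv), DMAP (0.5 equiv), pyridine, CH2Cl2, 40 °C
Reagents that add atoms: none
Why: DMAP-catalysed esterification of the hindered axial C9 hydroxyl with the acid chloride; pyridine is used in place of a stronger amine to limit alkoxide-mediated acetyl migration, and the tigloyl E geometry is stable under these conditions.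

## Compound list

1 | (tert-butyldimethylsilyloxy)acetaldehyde | O=CCO[Si](C)(C)C(C)(C)C | starting material
2 | 1-(triphenylphosphoranylidene)propan-2-one | CC(=O)C=P(c1ccccc1)(c1ccccc1)c1ccccc1 | starting material
3 | (E)-5-(tert-butyldimethylsilyloxy)pent-3-en-2-one | CC(=O)/C=C/CO[Si](C)(C)C(C)(C)C | intermediate
4 | (E)-5-(tert-butyldimethylsilyloxy)-2-(triisopropylsilyloxy)penta-1,3-diene | C=C(O[Si](C(C)C)(C(C)C)C(C)C)/C=C/CO[Si](C)(C)C(C)(C)C | intermediate
5 | tiglaldehyde, (E)-2-methylbut-2-enal | C/C=C(\C)C=O | starting material
6 | 5-formyl-4,5-dimethyl-10-[(tert-butyldimethylsilyloxy)methyl]-2-(triisopropylsilyloxy)cyclohex-1-ene (methyls cis; formyl and C10 arm cis, trans to the methyls) | O=C[C@@]1(C)[C@H](C=C(O[Si](C(C)C)(C(C)C)C(C)C)C[C@@H]1C)CO[Si](C)(C)C(C)(C)C | intermediate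
7 | 4,5-dimethyl-5-vinyl-10-[(tert-butyldimethylsilyloxy)methyl]-2-(triisopropylsilyloxy)cyclohex-1-ene | C=C[C@@]1(C)[C@H](C=C(O[Si](C(C)C)(C(C)C)C(C)C)C[C@@H]1C)CO[Si](C)(C)C(C)(C)C | intermediate
8 | [4,5-dimethyl-5-vinyl-2,2-(ethylenedioxy)cyclohex-10-yl]methanol | C=C[C@@]1(C)[C@H](CC2(OCCO2)C[C@@H]1C)CO | intermediate
9 | 4,5-dimethyl-5-vinyl-2,2-(ethylenedioxy)cyclohexane-10-carbaldehyde | C=C[C@@]1(C)[C@H](CC2(OCCO2)C[C@@H]1C)C=O | intermediate
10 | 2-methylbut-1-en-3-yne | C=C(C)C#C | starting material
11 | (E)-3-methylbuta-1,3-dienylzirconocene chloride | C=C(C)/C=C/[Zr](Cl)(C1C=CC=C1)C1C=CC=C1 | intermediate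
12 | methyl[(E)-3-methylbuta-1,3-dienyl]zinc | C[Zn]/C=C/C(C)=C | intermediate
13 | (E)-1-[4,5-dimethyl-5-vinyl-2,2-(ethylenedioxy)cyclohex-10-yl]-4-methylpenta-2,4-dien-1-ol, both C9 epimers | C=C[C@@]1(C)[C@H](CC2(OCCO2)C[C@@H]1C)C(O)/C=C/C(C)=C | intermediate
14 | (E)-1-[4,5-dimethyl-5-vinyl-2,2-(ethylenedioxy)cyclohex-10-yl]-4-methylpenta-2,4-dien-1-one | C=C[C@@]1(C)[C@H](CC2(OCCO2)C[C@@H]1C)C(=O)/C=C/C(C)=C | intermediate
15 | C9-configured (E)-dienol | C=C[C@@]1(C)[C@H](CC2(OCCO2)C[C@@H]1C)[C@H](O)/C=C/C(C)=C | intermediate
16 | erythro (7S,8S)-7,8-epoxy-9-ol with isopropenyl on C7 | C=C[C@@]1(C)[C@H](CC2(OCCO2)C[C@@H]1C)[C@H](O)[C@@H]3O[C@H]3C(C)=C | intermediate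
17 | C8,C9-diol with (E)-2-methyl-3-(phenylsulfonyl)prop-1-enyl group on C8 | C=C[C@@]1(C)[C@H](CC2(OCCO2)C[C@@H]1C)[C@H](O)[C@H](O)/C=C(\C)CS(=O)(=O)c3ccccc3 | intermediate
18 | C8/C9 acetonide of 17 | C=C[C@@]1(C)[C@H](CC2(OCCO2)C[C@@H]1C)[C@@H]3OC(C)(C)O[C@@H]3/C=C(\C)CS(=O)(=O)c4ccccc4 | intermediate
19 | B-alkyl-9-borabicyclo[3.3.1]nonane from 18 | C(C[C@@]1(C)[C@H](CC2(OCCO2)C[C@@H]1C)[C@@H]3OC(C)(C)O[C@@H]3/C=C(\C)CS(=O)(=O)c4ccccc4)B5C6CCCC5CCC6 | intermediate
20 | primary alcohol (2-hydroxyethyl arm on C5) | OCC[C@@]1(C)[C@H](CC2(OCCO2)C[C@@H]1C)[C@@H]3OC(C)(C)O[C@@H]3/C=C(\C)CS(=O)(=O)c4ccccc4 | intermediate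
21 | ring A acetic acid (C5–CH2–CO2H) | OC(=O)C[C@@]1(C)[C@H](CC2(OCCO2)C[C@@H]1C)[C@@H]3OC(C)(C)O[C@@H]3/C=C(\C)CS(=O)(=O)c4ccccc4 | intermediate
22 | N-hydroxyphthalimide | O=C1c2ccccc2C(=O)N1O | starting material
23 | N-acyloxyphthalimide of 21 | O=C(C[C@@]1(C)[C@H](CC2(OCCO2)C[C@@H]1C)[C@@H]3OC(C)(C)O[C@@H]3/C=C(\C)CS(=O)(=O)c4ccccc4)ON5C(=O)c6ccccc6C5=O | intermediate
24 | primary C6 radical | [CH2][C@@]1(C)[C@H](CC2(OCCO2)C[C@@H]1C)[C@@H]3OC(C)(C)O[C@@H]3/C=C(\C)CS(=O)(=O)c4ccccc4 | intermediate
25 | tertiary C11 radical after ring closure | C[C](CS(=O)(=O)c1ccccc1)[C@H]2C[C@@]3(C)[C@H](CC4(OCCO4)C[C@@H]3C)[C@@H]5OC(C)(C)O[C@H]25 | intermediate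
26 | cis-decalin with C7 isopropenyl, C8/C9 acetonide, C2 dioxolane | C=C(C)[C@H]1C[C@@]2(C)[C@H](CC3(OCCO3)C[C@@H]2C)[C@@H]4OC(C)(C)O[C@H]14 | intermediate
27 | 8,9-dihydroxy-7-isopropenyl-4,5-dimethyl-cis-decalin-2-one | C=C(C)[C@H]1C[C@@]2(C)[C@H](CC(=O)C[C@@H]2C)[C@H](O)[C@@H]1O | intermediate
28 | 8-O-acetyl derivative of 27 | C=C(C)[C@H]1C[C@@]2(C)[C@H](CC(=O)C[C@@H]2C)[C@H](O)[C@@H]1OC(C)=O | intermediate
29 | tigloyl chloride, (E)-2-methylbut-2-enoyl chloride | C/C=C(\C)C(Cl)=O | starting material
30 | (4S,5R,7R,8R,9S,10S)-8-acetoxy-9-tigloyloxy-eremophil-11-en-2-one | C=C(C)[C@H]1C[C@@]2(C)[C@H](CC(=O)C[C@@H]2C)[C@H](OC(=O)/C(C)=C/C)[C@@H]1OC(C)=O | target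

## Step count and least certain steps

Total: 19 steps. Longest linear sequence: 19 steps (1 and 2 to 30); every step lies on this one sequence.

**Step 16 (key step).** The primary radical may be consumed before it cyclises. Hydrogen transfer from C8–H, which is allylic and next to oxygen and sits five atoms from C6, can compete with a 6-exo closure. Further reduction of the radical at the cathode would give the C5 methyl compound. Closure through the other chair would give the C7 epimer. The fallback moves radical generation away from the electrode into a known tin-mediated chain. It sets out from acid 21: Hunsdiecker-type iododecarboxylation (PhI(OAc)2, I2, irradiation) should give the neopentyl iodide F1, since iodine traps the radical far faster than it can cyclise. Irradiation of F1 with (Bu3Sn)2 in benzene then carries out the known radical allylation of an alkyl iodide by an allyl sulfone, here intramolecularly, and comes back to the route at 26.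

**Step 3.** Facial or endo/exo selectivity may be poor with a trisubstituted enal, and Mukaiyama-type addition of the silyl enol ether to the activated formyl group may compete. The fallback gives up catalytic enantiocontrol and resolves later. It sets out from 4 and 5: an achiral Lewis acid (Me2AlCl) gives racemic adduct, that is 6 together with its mirror image ent-6 F2. Steps 4 to 9 are run unchanged on the racemate, which carries along the mirror-image vinyl compound ent-7 F3, alcohol ent-8 F4, aldehyde ent-9 F5, dienol mixture ent-13 F6, dienone ent-14 F7 and dienol ent-15 F8. Step 10 then acts as a Sharpless kinetic resolution: the L-(+)-tartrate catalyst epoxidises only 15, the slow enantiomer ent-15 F8 is left behind, and the route is rejoined at 16 at the cost of half the material.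

**Step 9.** Facial selectivity may be too low with a small hydride, or conjugate reduction of the dienone may intervene. The fallback uses reagent control on an ynone, which reinforces the substrate preference. It sets out from 9: the lithium acetylide of 10, (3-methylbut-3-en-1-ynyl)lithium F9, adds to give the propargylic alcohols F10 as an epimer mixture. Dess–Martin oxidation gives the ynone F11. Noyori transfer hydrogenation with RuCl[(S,S)-TsDPEN](p-cymene) in isopropanol should give the single propargylic alcohol F12. Trans-reduction of F12 with NaAlH2(OCH2CH2OMe)2 in THF returns to the route at 15.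

**Step 10.** Epoxidation at so hindered a carbinol may be slow, and the Lewis-acidic titanium may open the vinyl epoxide once it has formed. The fallback installs the epoxide before the carbinol. It sets out from 14: Julia–Colonna epoxidation (poly-L-leucine, urea–hydrogen peroxide, DBU) of the α,β-olefin should give the epoxy ketone F13. Chelation-controlled reduction of F13 with Zn(BH4)2, which gives the erythro epoxy alcohol and agrees with the Felkin–Anh preference, comes back at 16.

**Step 13.** Hydroboration may also touch the C7=C11 olefin, and the basic peroxide work-up may isomerise the allylic sulfone into conjugation. The fallback avoids borane and base. It sets out from 18: aldehyde-selective Wacker oxidation (PdCl2(PhCN)2, CuCl2·2H2O, AgNO2, t-BuOH/MeNO2, O2) of the hindered vinyl group gives the aldehyde F14. Pinnick oxidation of F14 (NaClO2, NaH2PO4, 2-methylbut-2-ene) returns at 21.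

**Step 19.** Acetyl migration from O8 to O9 may precede a slow acylation of the axial C9 hydroxyl, which would give the transposed diester. The fallback changes the order of acylation. It sets out from 27: selective silylation of the equatorial C8 hydroxyl (Et3SiCl, imidazole) gives the 8-O-triethylsilyl ether F15. Tigloylation of C9 with 29 and DMAP at 60 °C gives the silyl tiglate F16, in which no acyl group can migrate. HF·pyridine gives the 9-tiglate 8-alcohol F17, and acetylation of F17 (Ac2O, DMAP) reaches 30.

## Further compounds

F1 | step 16 | neopentyl iodide from 21 (C5–CH2–I) | IC[C@@]1(C)[C@H](CC2(OCCO2)C[C@@H]1C)[C@@H]3OC(C)(C)O[C@@H]3/C=C(\C)CS(=O)(=O)c4ccccc4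
F2 | step 3 | ent-6 | O=C[C@]1(C)[C@@H](C=C(O[Si](C(C)C)(C(C)C)C(C)C)C[C@H]1C)CO[Si](C)(C)C(C)(C)C
F3 | step 3 | ent-7 | C=C[C@]1(C)[C@@H](C=C(O[Si](C(C)C)(C(C)C)C(C)C)C[C@H]1C)CO[Si](C)(C)C(C)(C)C
F4 | step 3 | ent-8 | C=C[C@]1(C)[C@@H](CC2(OCCO2)C[C@H]1C)CO
F5 | step 3 | ent-9 | C=C[C@]1(C)[C@@H](CC2(OCCO2)C[C@H]1C)C=O
F6 | step 3 | ent-13, both C9 epimers | C=C[C@]1(C)[C@@H](CC2(OCCO2)C[C@H]1C)C(O)/C=C/C(C)=C
F7 | step 3 | ent-14 | C=C[C@]1(C)[C@@H](CC2(OCCO2)C[C@H]1C)C(=O)/C=C/C(C)=C
F8 | step 3 | ent-15 | C=C[C@]1(C)[C@@H](CC2(OCCO2)C[C@H]1C)[C@@H](O)/C=C/C(C)=C
F9 | step 9 | (3-methylbut-3-en-1-ynyl)lithium | [Li]C#CC(C)=C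
F10 | step 9 | propargylic alcohols, both C9 epimers | C=C[C@@]1(C)[C@H](CC2(OCCO2)C[C@@H]1C)C(O)C#CC(C)=C
F11 | step 9 | ynone | C=C[C@@]1(C)[C@H](CC2(OCCO2)C[C@@H]1C)C(=O)C#CC(C)=C
F12 | step 9 | C9-configured propargylic alcohol | C=C[C@@]1(C)[C@H](CC2(OCCO2)C[C@@H]1C)[C@H](O)C#CC(C)=C
F13 | step 10 | (7S,8R)-7,8-epoxy-9-ketone | C=C[C@@]1(C)[C@H](CC2(OCCO2)C[C@@H]1C)C(=O)[C@@H]3O[C@H]3C(C)=C
F14 | step 13 | aldehyde (C5–CH2–CHO) | O=CC[C@@]1(C)[C@H](CC2(OCCO2)C[C@@H]1C)[C@@H]3OC(C)(C)O[C@@H]3/C=C(\C)CS(=O)(=O)c4ccccc4
F15 | step 19 | 8-O-triethylsilyl ether of 27 | C=C(C)[C@H]1C[C@@]2(C)[C@H](CC(=O)C[C@@H]2C)[C@H](O)[C@@H]1O[Si](CC)(CC)CC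
F16 | step 19 | 8-O-triethylsilyl 9-O-tigloyl derivative of 27 | C=C(C)[C@H]1C[C@@]2(C)[C@H](CC(=O)C[C@@H]2C)[C@H](OC(=O)/C(C)=C/C)[C@@H]1O[Si](CC)(CC)CC
F17 | step 19 | 9-O-tigloyl derivative of 27 (C8 hydroxyl free) | C=C(C)[C@H]1C[C@@]2(C)[C@H](CC(=O)C[C@@H]2C)[C@H](OC(=O)/C(C)=C/C)[C@@H]1O
A1 | alternative 1 | 2-methoxy-5-methyl-1,4-benzoquinone | COC1=CC(=O)C(C)=CC1=O
A2 | alternative 1 | (E)-1-(tert-butyldimethylsilyloxy)buta-1,3-diene | C=C/C=C/O[Si](C)(C)C(C)(C)C
A3 | alternative 1 | cis-fused methoxy enedione adduct with C9 silyl ether and C7=C8 olefin | C1C[C@@]2(C)[C@H](C(=O)C(OC)=CC2=O)[C@H](O[Si](C)(C)C(C)(C)C)C=1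
A4 | alternative 2 | cis-decalin C8 ketone with C9 dimethyl ketal, C3=C4 olefin and C2 silyl ether | C1C[C@@]2(C)[C@H](C[C@H](O[Si](C)(C)C(C)(C)C)C=C2C)C(OC)(OC)C1=O
A5 | alternative 3 | cis-decalin with free C8 hydroxyl, C9 4-methoxybenzyl ether, C7 isopropenyl and C2 dioxolane | C=C(C)[C@H]1C[C@@]2(C)[C@H](CC3(OCCO3)C[C@@H]2C)[C@H](OCc2ccc(OC)cc2)[C@@H]1O
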